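## Retrosynthetic overview

1. Marchantinquinone (16) comes from its MOM ether 15, which comes from macrocyclic phenol 14 by para-oxidation; the quinone ring is created last, from a resorcinol-derived ring.
2. The 18-membered ring of 14 is closed by an intramolecular Ullmann etherification of seco-bromide 13; the 2-alkylresorcinol is symmetric, so either OH gives the same macrocycle.
3. Key disconnection: the resorcinol C2–CH2 bond (future quinone C3–CH2), made by anti-Markovnikov addition of the aryl radical from unprotected 2-iodoresorcinol (2) to styrene 9. The second ArCH2–CH2Ar bridge is made the same way from 1-bromo-3-iodobenzene (12).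
4. The two styrenes come from vinylation of diaryl ether 7, first at Br and later at Cl; 7 comes from 4-chlorophenol and 4-bromophenol.
5. Ring order: the four benzene rings are bought (1, 3, 6, 12); the macrocycle forms in step 9; the quinone forms in step 10.

Assumption: the target has no stereocentres and is achiral, so there is no configuration to set and the route delivers the single constitution given.

## Route

**Step 1**
Reactants: 1 resorcinol
Product: 2 2-iodoresorcinol (2-iodobenzene-1,3-diol)
Conditions: I2, NaHCO3, H2O, 0 °C → rt
Reagents that add atoms: iodine, II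
Why: Electrophilic aromatic iodination under weakly basic aqueous conditions goes selectively to C2, between the two OH groups, giving the symmetric iodide.

**Step 2**
Reactants: 3 4-chlorophenol
Product: 4 4-chloro-2-iodophenol
Conditions: NIS (1.05 equiv), TsOH (10 mol%), MeCN, rt
Reagents that add atoms: N-iodosuccinimide, O=C1CCC(=O)N1I
Why: Electrophilic aromatic substitution; the para position is blocked by Cl, so mono-iodination occurs ortho to OH.

**Step 3**
Reactants: 4 4-chloro-2-iodophenol
Product: 5 4-chloro-2-iodo-1-(methoxymethoxy)benzene
Conditions: MOMCl, i-Pr2NEt, CH2Cl2, 0 °C → rt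
Reagents that add atoms: chloromethyl methyl ether, COCCl
Why: O-alkylation to the MOM acetal stops the o-iodophenol from self-coupling in step 4 and keeps this oxygen masked through the macrocyclisation and the oxidation.

**Step 4**
Reactants: 5 4-chloro-2-iodo-1-(methoxymethoxy)benzene; 6 4-bromophenol (1.2 equiv)
Product: 7 2-(4-bromophenoxy)-4-chloro-1-(methoxymethoxy)benzene
Conditions: CuI (10 mol%), picolinic acid (20 mol%), K3PO4, DMSO, 80 °C
Reagents that add atoms: none
Why: Ullmann-type Cu-catalysed diaryl ether synthesis; the C–I bond reacts much faster than C–Cl or the C–Br of the electron-rich phenoxide 6, so the halogens end up differentiated (Br on one ring, Cl on the other).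

**Step 5**
Reactants: 7 2-(4-bromophenoxy)-4-chloro-1-(methoxymethoxy)benzene; 8 potassium vinyltrifluoroborate
Product: 9 4-chloro-2-(4-ethenylphenoxy)-1-(methoxymethoxy)benzene
Conditions: PdCl2(dppf) (3 mol%), Cs2CO3, THF/H2O (9:1), 80 °C
Reagents that add atoms: potassium vinyltrifluoroborate (compound 8), C=C[B-](F)(F)F.[K+]
Why: Suzuki–Miyaura vinylation; with a dppf catalyst Pd inserts into C–Br and leaves the electron-rich C–Cl untouched.

**Step 6 (key step)**
Reactants: 9 4-chloro-2-(4-ethenylphenoxy)-1-(methoxymethoxy)benzene (1 equiv, 0.2 M); 2 2-iodoresorcinol (3 equiv)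
Product: 10 2-[2-(4-{[5-chloro-2-(methoxymethoxy)phenyl]oxy}phenyl)ethyl]benzene-1,3-diol
Conditions: 10-phenylphenothiazine (5 mol%), cyclohexanethiol (10 mol%), HCO2Na (4 equiv), DMSO/H2O (19:1), blue LEDs, rt, Ar
Reagents that add atoms: none
Why: Proposed new method: the photoexcited phenothiazine cleaves the C–I bond of 2 by electron transfer to give the 2,6-dihydroxyphenyl σ-radical, which adds to the terminal carbon of styrene 9 (about 10^8 M⁻¹ s⁻¹, anti-Markovnikov because it forms the benzylic radical); that radical is quenched by H-atom transfer from the thiol (or by 1,5-H transfer from an ortho OH), with formate turning the cycle over. The iodide is used in excess because hydrodeiodination is the main competing path, and the aryl chloride is too hard to reduce to interfere. The closest known reaction type is the photoredox/thiol anti-Markovnikov hydroarylation of alkenes with aryl halides (and tin-hydride-mediated aryl-radical additions to alkenes).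

**Step 7**
Reactants: 10 (chloride from step 6); 8 potassium vinyltrifluoroborate
Product: 11 2-[2-(4-{[5-ethenyl-2-(methoxymethoxy)phenyl]oxy}phenyl)ethyl]benzene-1,3-diol
Conditions: Pd(OAc)2 (3 mol%), XPhos (6 mol%), Cs2CO3 (4 equiv), THF/H2O (10:1), 80 °C
Reagents that add atoms: potassium vinyltrifluoroborate (compound 8), C=C[B-](F)(F)F.[K+]
Why: Suzuki–Miyaura vinylation of an unhindered electron-rich aryl chloride, enabled by the bulky biarylphosphine; the free phenols are tolerated with extra base and the MOM acetal is base-stable.

**Step 8**
Reactants: 11 (styrene from step 7, 1 equiv); 12 1-bromo-3-iodobenzene (3 equiv)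
Product: 13 2-[2-(4-{[5-[2-(3-bromophenyl)ethyl]-2-(methoxymethoxy)phenyl]oxy}phenyl)ethyl]benzene-1,3-diol
Conditions: 10-phenylphenothiazine (5 mol%), cyclohexanethiol (10 mol%), HCO2Na (4 equiv), DMSO/H2O (19:1), blue LEDs, rt; stop when 11 is consumed
Reagents that add atoms: none
Why: Proposed new method: the same aryl-radical anti-Markovnikov hydroarylation as step 6, here with a simple aryl iodide; electron transfer cleaves C–I far faster than C–Br, so the 3-bromophenyl radical adds to the styrene terminus and the bromide survives for step 9. The closest known reaction type is photoredox hydroarylation of alkenes with aryl halides and chemoselective photoredox C–I over C–Br activation.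

**Step 9**
Reactants: 13 (seco-bromide from step 8)
Product: 14 MOM-protected macrocyclic phenol: the 18-membered marchantin-type ring in which the resorcinol-derived ring carries the new aryl ether oxygen on one side of the CH2CH2 bridge and a free OH on the other
Conditions: CuI (1 equiv), N,N-dimethylglycine (2 equiv), Cs2CO3 (4 equiv), dioxane, 100 °C, syringe-pump addition to 2 mM
Reagents that add atoms: none
Why: Intramolecular Ullmann diaryl ether macrocyclisation; the two resorcinol OH groups are equivalent, so only one macrocycle can form, and with a single C–Br only one arylation is possible.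

**Step 10**
Reactants: 14 (macrocyclic phenol)
Product: 15 marchantinquinone O-methoxymethyl ether (2-aryloxy-3-alkyl-1,4-benzoquinone macrocycle, catechol-ring OH still as MOM ether)
Conditions: Fremy's salt (3 equiv), KH2PO4 buffer, acetone/H2O, rt
Reagents that add atoms: potassium nitrosodisulfonate, [K+].[K+].[O]N(S(=O)(=O)[O-])S(=O)(=O)[O-]
Why: Teuber oxidation: the nitroxide abstracts the phenolic H and a second equivalent couples at the free para carbon of the phenoxyl radical to give the p-quinone; the other oxygenated ring is fully etherified and cannot form a phenoxyl radical.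

**Step 11**
Reactants: 15 (MOM-protected quinone)
Product: 16 marchantinquinone
Conditions: TFA, CH2Cl2, 0 °C → rt
Reagents that add atoms: none
Why: Acid-catalysed acetal cleavage with a non-nucleophilic acid frees the phenol without adding to or displacing the aryloxy group from the quinone.

## Compound list

1 | resorcinol | Oc1cccc(O)c1 | starting material
2 | 2-iodoresorcinol | Oc1cccc(O)c1I | intermediate
3 | 4-chlorophenol | Oc1ccc(Cl)cc1 | starting material
4 | 4-chloro-2-iodophenol | Oc1ccc(Cl)cc1I | intermediate
5 | 4-chloro-2-iodo-1-(methoxymethoxy)benzene | COCOc1ccc(Cl)cc1I | intermediate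
6 | 4-bromophenol | Oc1ccc(Br)cc1 | starting material
7 | 2-(4-bromophenoxy)-4-chloro-1-(methoxymethoxy)benzene | COCOc1ccc(Cl)cc1Oc1ccc(Br)cc1 | intermediate
8 | potassium vinyltrifluoroborate | C=C[B-](F)(F)F.[K+] | starting material
9 | 4-chloro-2-(4-ethenylphenoxy)-1-(methoxymethoxy)benzene | COCOc1ccc(Cl)cc1Oc1ccc(C=C)cc1 | intermediate
10 | 2-[2-(4-{[5-chloro-2-(methoxymethoxy)phenyl]oxy}phenyl)ethyl]benzene-1,3-diol | COCOc1ccc(Cl)cc1Oc1ccc(CCc2c(O)cccc2O)cc1 | intermediate
11 | 2-[2-(4-{[5-ethenyl-2-(methoxymethoxy)phenyl]oxy}phenyl)ethyl]benzene-1,3-diol | COCOc1ccc(C=C)cc1Oc1ccc(CCc2c(O)cccc2O)cc1 | intermediate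
12 | 1-bromo-3-iodobenzene | Brc1cccc(I)c1 | starting material
13 | 2-[2-(4-{[5-[2-(3-bromophenyl)ethyl]-2-(methoxymethoxy)phenyl]oxy}phenyl)ethyl]benzene-1,3-diol | COCOc1ccc(CCc2cccc(Br)c2)cc1Oc1ccc(CCc2c(O)cccc2O)cc1 | intermediate
14 | MOM-protected macrocyclic phenol (18-membered bis-bibenzyl diaryl ether) | COCOc1ccc2cc1Oc1ccc(cc1)CCc1c(O)cccc1Oc1cccc(c1)CC2 | intermediate
15 | marchantinquinone O-methoxymethyl ether | COCOc1ccc2cc1Oc1ccc(cc1)CCC1=C(Oc3cccc(c3)CC2)C(=O)C=CC1=O | intermediate
16 | marchantinquinone | O=C1C=CC(=O)C2=C1CCc1ccc(cc1)Oc1cc(ccc1O)CCc1cccc(c1)O2 | target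

## Summary

Total steps: 11.
Longest linear sequence: 10 (4-chlorophenol 3 → 16, steps 2–11); step 1 is a one-step side branch.

Steps most likely to fail:

1. **Step 6 (and step 8, which shares the risk).** The aryl radical may be reduced before it adds, the styrene may telomerise, or electron transfer to the electron-rich iodide may be slow. Fallback: reverse the polarity of the coupling. Convert styrene 9 to the primary bromide ArCH2CH2Br by radical anti-Markovnikov HBr addition, then join it to 2 (as its bis-MOM ether if needed) by silyl-radical-mediated Ni/photoredox cross-electrophile coupling, so the same bond comes from a primary alkyl radical.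
2. **Step 9.** The hindered phenoxide and high dilution may favour oligomers or debromination. Fallback: move the ring closure to the C–C bridge. Mono-O-arylate diol 11 with excess 1,3-diiodobenzene (Ullmann), then close the 18-membered ring by intramolecular aryl-radical addition to the styrene under high dilution.
3. **Step 10.** The macrocycle may be poorly soluble, or ortho-quinone formation and over-oxidation may compete. Fallback: introduce the para oxygen through nitrogen. Azo-couple 14 with benzenediazonium at the free para position, reduce with Na2S2O4 to the p-aminophenol, and oxidise mildly (FeCl3 or air) to the quinone before removing the MOM group.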